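Which species holds most of the substrate after 6.0 h, and how much of it, when reagent is charged level with substrate and when it is charged in excess?

- summer: substrate 0.97 M; reagent 0.970 M; time 6.0 h
- midnight: substrate 0.97 M; reagent 1.50 M; time 6.0 h

- which of these there is most of at the end, counted by the substrate in it, summer (isomer of the product / triple product / substrate / double product)
- which of these there is most of at the end, counted by the substrate in it, midnight (isomer of the product / triple product / substrate / double product)
- amount of the one of these that there is most of at the end, in percent of the substrate charged, summer
- amount of the one of these that there is most of at the end, in percent of the substrate charged, midnight

    reagent + double product → triple product + by-product (k1 = 0.0046 M⁻¹ s⁻¹)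
    substrate + reagent → mono adduct + by-product (k2 = 0.014 M⁻¹ s⁻¹)
    mono adduct ⇌ isomer of the product (K3 = 2.7, k3 = 0.0013 s⁻¹)
    reagent + mono adduct → double product + by-product (k4 = 0.054 M⁻¹ s⁻¹)

The bench rule for the summer flask, whose reagent-to-substrate ratio r is 1.00, says that one reagent per substrate gives mono adduct. That rule holds when the first addition outruns the second, but here the selectivity factor S, the rate constant for reagent on mono adduct over that for reagent on substrate, is 3.86, so mono adduct is attacked faster than substrate at equal concentration. The rule therefore fails, and something else can be frozen. As substrate falls, the ratio of mono adduct to substrate climbs to a plateau at which the two fall in step, ρ, equal to one over S minus one, 0.350.

I count the isomer with mono adduct, since each holds one reagent's worth, and I leave isomerisation out of the ratio because its forward half-life of 8.89 min is longer than the substrate's 0.85 min at summer charges. Double and triple product stay in one count, the rate constant of the triple-forming step being smaller than that of the double-forming step by a factor of 11.7. If the whole reagent charge reacts, which the same half-life against 6.0 h suggests, the balance gives a substrate fraction of (2 − r)/(2 + ρ).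

For summer that is 42.6%, with double and triple product together level at 42.6%, and any triple product then lowers the double product, so substrate leads. For midnight it is 19.3% of substrate against 73.9% of double and triple product, a sum that I do not split.

The forecast names substrate at 44% (40% to 48%) for summer, on the ground that “the reagent balance then forces substrate to equal double product plus twice the triple product”. For midnight, as a separate case with 1.50 M of reagent, it names double product at 52% (47% to 57%), a figure for double product by itself, which is a split that my sum does not make.

The simulation gives substrate leading in summer at 44.3% and double product leading at midnight at 51.4%, each inside the forecast's range, while midnight substrate reads 24.0% against my 19.3%. In summer, with reagent at 0%, mono adduct plus isomer read 0.358 per substrate against ρ of 0.350. The midnight flask charged instead with 0.90 M of reagent reckons to 45.6% substrate. It holds 47.3%, so substrate leads double product at 32.7%, and its mono adduct plus isomer read 0.346 per substrate.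

(The constants used here are those of an exercise; no experiment stands behind them.)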